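**Plan**

- Ring numbering used below: C1 (C–OMe), C2 (=CH), C3 (C=O), C4 (quaternary epoxide carbon carrying the farnesyl chain), C5 (epoxide CH), C6 (CHOH).
- Retrosynthetic cuts, in order: the C5–O epoxide bond (C4 alkoxide displacing a C5 sulfonate), the ring bond C5–C6, C1–OMe, C2–C3, the C4–O bond, and last C4–CH2 (farnesyl).
- Enabling feature: C6 is the γ-carbon of the C3(=O)–C2=C1(OMe) vinylogous ester and C5 is an aldehyde-level carbon on quaternary C4. C5–C6 is therefore an intramolecular vinylogous aldol bond, with a single acidic site and a non-enolisable aldehyde.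
- Forward order: farnesyl bromide and 2-bromoallyl alcohol are joined, the allyl alcohol is epoxidised, and the two CH2O arms are differentiated (CH2OPMB becomes C5, CH2OH becomes C3). The chain is extended to an ynone and then an (E)-β-methoxy enone, the keto aldehyde is unveiled, the only carbocycle closes in step 11, and the epoxide closes in step 13.
- Stereochemistry: C4 comes from Sharpless epoxidation with L-(+)-tartrate. C5 and C6 are relayed from C4 in the aldol ring closure. C5 is inverted once when the epoxide closes, which gives the cis epoxy alcohol.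

Key step: step 11

Assumption: the tert-butyldiphenylsilyl ether of propargyl alcohol used in step 6 is treated as a purchasable compound; it is otherwise one silylation away from propargyl alcohol.

**Route**

Step 1
Reactants: 1 2-bromoallyl alcohol (2-bromoprop-2-en-1-ol); 2 (2E,6E)-farnesyl bromide
Product: 5 (4E,8E)-5,9,13-trimethyl-2-methylidenetetradeca-4,8,12-trien-1-ol, via dilithiated allyl alcohol 3 (not isolated), via alkenylzinc chloride 4 (not isolated)
Conditions: t-BuLi (3.1 equiv), Et2O, −78 → 0 °C; ZnCl2, THF, 0 °C; then 2, Pd(PPh3)4 (3 mol %), 0 °C → rt; aq. NH4Cl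
Reagents that add atoms: none
Why: Bromine–lithium exchange on the lithium alkoxide gives the 2-lithioallyl alkoxide, which after transmetalation to zinc should undergo a Negishi coupling with the allylic bromide under zerovalent palladium; alkenyl–allyl couplings of this kind join the alkenyl group to the unsubstituted allyl terminus and keep the E geometry of prenyl-type partners.

Step 2
Reactants: 5 (4E,8E)-5,9,13-trimethyl-2-methylidenetetradeca-4,8,12-trien-1-ol
Product: 6 [(2S)-2-[(2E,6E)-3,7,11-trimethyldodeca-2,6,10-trien-1-yl]oxiran-2-yl]methanol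
Conditions: Ti(OiPr)4 (10 mol %), L-(+)-diisopropyl tartrate (12 mol %), t-BuOOH, 4 Å molecular sieves, CH2Cl2, −20 °C
Reagents that add atoms: tert-butyl hydroperoxide, CC(C)(C)OO
Why: In the Sharpless asymmetric epoxidation the titanium tartrate complex binds the allylic hydroxyl, so only the 1,1-disubstituted allylic alkene is oxidised, and the L-(+)-tartrate ligand should deliver oxygen to the face that gives the (S)-epoxy alcohol, which creates the future C4 stereocentre.

Step 3
Reactants: 6 [(2S)-2-[(2E,6E)-3,7,11-trimethyldodeca-2,6,10-trien-1-yl]oxiran-2-yl]methanol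
Product: 7 (2S,4E,8E)-2-{[(4-methoxybenzyl)oxy]methyl}-5,9,13-trimethyltetradeca-4,8,12-triene-1,2-diol
Conditions: 4-methoxybenzyl alcohol (4 equiv), NaH (2.2 equiv), DMF, 0 → 60 °C
Reagents that add atoms: 4-methoxybenzyl alcohol, COc1ccc(CO)cc1
Why: Base-mediated SN2 opening of the epoxide by the benzylic alkoxide occurs at the unhindered CH2 terminus and leaves the C–O bond at the quaternary carbon, and so its configuration, intact; the Payne rearrangement open to the substrate alkoxide is degenerate for a 2-substituted glycidol and cannot erode optical purity.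

Step 4
Reactants: 7 (2S,4E,8E)-2-{[(4-methoxybenzyl)oxy]methyl}-5,9,13-trimethyltetradeca-4,8,12-triene-1,2-diol
Product: 8 (2R,4E,8E)-2-{[(4-methoxybenzyl)oxy]methyl}-5,9,13-trimethyl-1,2-bis[(triethylsilyl)oxy]tetradeca-4,8,12-triene
Conditions: Et3SiOTf (2.5 equiv), 2,6-lutidine, CH2Cl2, −78 → 0 °C
Reagents that add atoms: triethylsilyl trifluoromethanesulfonate, CC[Si](CC)(CC)OS(=O)(=O)C(F)(F)F
Why: Silylation with a silyl triflate and 2,6-lutidine protects even the tertiary hydroxyl and does not disturb the 4-methoxybenzyl ether.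

Step 5
Reactants: 8 (2R,4E,8E)-2-{[(4-methoxybenzyl)oxy]methyl}-5,9,13-trimethyl-1,2-bis[(triethylsilyl)oxy]tetradeca-4,8,12-triene
Product: 9 (2R,4E,8E)-2-{[(4-methoxybenzyl)oxy]methyl}-5,9,13-trimethyl-2-[(triethylsilyl)oxy]tetradeca-4,8,12-trienal
Conditions: (COCl)2, DMSO, CH2Cl2, −78 → −40 °C; Et3N, −78 → 0 °C
Reagents that add atoms: none
Why: Under Swern conditions a primary triethylsilyl ether is cleaved and oxidised to the aldehyde in one operation while the tertiary silyl ether and the benzylic ether are inert; the aldehyde has no α-hydrogen and cannot epimerise.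

Step 6
Reactants: 9 (2R,4E,8E)-2-{[(4-methoxybenzyl)oxy]methyl}-5,9,13-trimethyl-2-[(triethylsilyl)oxy]tetradeca-4,8,12-trienal; 10 tert-butyl(diphenyl)(prop-2-yn-1-yloxy)silane
Product: 12 (5R,7E,11E)-1-[(tert-butyldiphenylsilyl)oxy]-5-{[(4-methoxybenzyl)oxy]methyl}-8,12,16-trimethyl-5-[(triethylsilyl)oxy]heptadeca-7,11,15-trien-2-yn-4-ol (mixture of C4 carbinol epimers), via lithium acetylide 11 (not isolated)
Conditions: 10, n-BuLi, THF, −78 °C; then 9, −78 °C; aq. NH4Cl at −78 °C
Reagents that add atoms: none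
Why: This is the 1,2-addition of a lithium acetylide to an aldehyde; the carbinol epimer mixture is of no consequence because step 7 oxidises it, and the cold quench should prevent 1,2-silyl migration to the new alkoxide.

Step 7
Reactants: 12 (5R,7E,11E)-1-[(tert-butyldiphenylsilyl)oxy]-5-{[(4-methoxybenzyl)oxy]methyl}-8,12,16-trimethyl-5-[(triethylsilyl)oxy]heptadeca-7,11,15-trien-2-yn-4-ol
Product: 13 (5R,7E,11E)-1-[(tert-butyldiphenylsilyl)oxy]-5-{[(4-methoxybenzyl)oxy]methyl}-8,12,16-trimethyl-5-[(triethylsilyl)oxy]heptadeca-7,11,15-trien-2-yn-4-one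
Conditions: Dess–Martin periodinane, NaHCO3, CH2Cl2, 0 °C → rt
Reagents that add atoms: none
Why: Dess–Martin oxidation converts the propargylic alcohol into the ynone under buffered conditions that spare the silyl ethers and the trisubstituted alkenes.

Step 8
Reactants: 13 (5R,7E,11E)-1-[(tert-butyldiphenylsilyl)oxy]-5-{[(4-methoxybenzyl)oxy]methyl}-8,12,16-trimethyl-5-[(triethylsilyl)oxy]heptadeca-7,11,15-trien-2-yn-4-one
Product: 14 (2E,5R,7E,11E)-1-[(tert-butyldiphenylsilyl)oxy]-2-methoxy-5-{[(4-methoxybenzyl)oxy]methyl}-8,12,16-trimethyl-5-[(triethylsilyl)oxy]heptadeca-2,7,11,15-tetraen-4-one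
Conditions: MeOH, PMe3 (20 mol %), CH2Cl2, 0 °C → rt
Reagents that add atoms: methanol, CO
Why: Phosphine-catalysed oxa-Michael addition of methanol to the ynone places the methoxy group on the β-carbon (C1), and equilibration through reversible phosphine addition should lead to the more stable (E)-β-methoxy enone, in which C6 is cis to the C3 carbonyl.

Step 9
Reactants: 14 (2E,5R,7E,11E)-1-[(tert-butyldiphenylsilyl)oxy]-2-methoxy-5-{[(4-methoxybenzyl)oxy]methyl}-8,12,16-trimethyl-5-[(triethylsilyl)oxy]heptadeca-2,7,11,15-tetraen-4-one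
Product: 15 (2E,5R,7E,11E)-1-[(tert-butyldiphenylsilyl)oxy]-5-(hydroxymethyl)-2-methoxy-8,12,16-trimethyl-5-[(triethylsilyl)oxy]heptadeca-2,7,11,15-tetraen-4-one
Conditions: DDQ, CH2Cl2/pH 7 buffer, 0 °C
Reagents that add atoms: none
Why: Oxidative cleavage of the 4-methoxybenzyl ether with DDQ under buffered conditions leaves silyl ethers, isolated alkenes and the vinylogous ester alone; the primary alcohol is carried on at once so that acid-catalysed addition to C1 has no opportunity.

Step 10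
Reactants: 15 (2E,5R,7E,11E)-1-[(tert-butyldiphenylsilyl)oxy]-5-(hydroxymethyl)-2-methoxy-8,12,16-trimethyl-5-[(triethylsilyl)oxy]heptadeca-2,7,11,15-tetraen-4-one
Product: 16 (2R,4E)-6-[(tert-butyldiphenylsilyl)oxy]-5-methoxy-3-oxo-2-[(triethylsilyl)oxy]-2-[(2E,6E)-3,7,11-trimethyldodeca-2,6,10-trien-1-yl]hex-4-enal
Conditions: Dess–Martin periodinane, NaHCO3, CH2Cl2, 0 °C
Reagents that add atoms: none
Why: Dess–Martin oxidation of the neopentyl-type primary alcohol gives the non-enolisable C5 aldehyde under neutral conditions that the vinylogous ester tolerates.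

Step 11
Reactants: 16 (2R,4E)-6-[(tert-butyldiphenylsilyl)oxy]-5-methoxy-3-oxo-2-[(triethylsilyl)oxy]-2-[(2E,6E)-3,7,11-trimethyldodeca-2,6,10-trien-1-yl]hex-4-enal
Product: 18 (4S,5S,6R)-4-[(tert-butyldiphenylsilyl)oxy]-5-hydroxy-3-methoxy-6-[(triethylsilyl)oxy]-6-[(2E,6E)-3,7,11-trimethyldodeca-2,6,10-trien-1-yl]cyclohex-2-en-1-one, via potassium dienolate 17 (not isolated)
Conditions: KN(SiMe3)2 (1.1 equiv, added over 1 h), THF (0.005 M), −78 → −40 °C; AcOH, −78 °C
Reagents that add atoms: none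
Why: KN(SiMe3)2 removes a proton from C6, the only acidic position because C4 is quaternary and the aldehyde has no α-hydrogen, and the γ-carbon of the resulting potassium dienolate (O–C3=C2–C1=C6) adds to the C5 aldehyde; the closest known reaction type is the γ-selective vinylogous aldol addition of β-alkoxy enone and enoate dienolates, used here within one molecule. The six-membered ring closes in a 6-(enolendo)-exo-trig mode, which demands the dienolate rotamer with C4 cis to C1 across C3–C2; because hexamethyldisilazane is of similar acidity to the γ-CH, slow addition of base should keep proton transfer reversible, so the unproductive rotamer is returned to the enone while the reactive one is drained by cyclisation. C5 is set by C4: in the chair-like transition state the C4 silyloxy group lies equatorial and anti to the forming bond (polar Felkin–Anh) and, with the non-chelating potassium counter-ion, the aldehyde oxygen points equatorially away from the dienolate oxygen, which places C5–O trans to C4–O. C6 is set in the same chair: the bulky silyloxy substituent takes the outer position on the dienolate terminus and becomes equatorial, trans to C5–O and cis to C4–O. The step needs γ- rather than α-attack, which is secured because α-attack would form a four-membered ring, and it needs kinetic control, which low temperature and the cold acidic quench secure by forestalling retro-aldol cleavage.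

Step 12
Reactants: 18 (4S,5S,6R)-4-[(tert-butyldiphenylsilyl)oxy]-5-hydroxy-3-methoxy-6-[(triethylsilyl)oxy]-6-[(2E,6E)-3,7,11-trimethyldodeca-2,6,10-trien-1-yl]cyclohex-2-en-1-one
Product: 19 (4S,5S,6R)-4-[(tert-butyldiphenylsilyl)oxy]-5,6-dihydroxy-3-methoxy-6-[(2E,6E)-3,7,11-trimethyldodeca-2,6,10-trien-1-yl]cyclohex-2-en-1-one
Conditions: HF·pyridine, pyridine, THF, 0 °C → rt
Reagents that add atoms: none
Why: Buffered HF·pyridine cleaves a triethylsilyl ether far faster than a tert-butyldiphenylsilyl ether (selective desilylation), and because it removes the triethylsilyl group from either the C4 or the C5 oxygen, any silyl shift in step 11 converges on the same diol.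

Step 13
Reactants: 19 (4S,5S,6R)-4-[(tert-butyldiphenylsilyl)oxy]-5,6-dihydroxy-3-methoxy-6-[(2E,6E)-3,7,11-trimethyldodeca-2,6,10-trien-1-yl]cyclohex-2-en-1-one
Product: 21 (1R,5S,6R)-5-[(tert-butyldiphenylsilyl)oxy]-4-methoxy-1-[(2E,6E)-3,7,11-trimethyldodeca-2,6,10-trien-1-yl]-7-oxabicyclo[4.1.0]hept-3-en-2-one, via C5 mesylate 20 (not isolated)
Conditions: MsCl (1.2 equiv), Et3N, CH2Cl2, −20 °C; then DBU, 0 °C → rt
Reagents that add atoms: none
Why: Selective sulfonylation of the secondary C5 hydroxyl beside the hindered tertiary C4 hydroxyl is followed by intramolecular Williamson (SN2) displacement by the C4 alkoxide, which inverts C5 and closes the epoxide on the face syn to the C6 oxygen; the C6 oxygen stays silylated and cannot compete.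

Step 14
Reactants: 21 (1R,5S,6R)-5-[(tert-butyldiphenylsilyl)oxy]-4-methoxy-1-[(2E,6E)-3,7,11-trimethyldodeca-2,6,10-trien-1-yl]-7-oxabicyclo[4.1.0]hept-3-en-2-one
Product: 22 yanuthone X2, (1R,5S,6R)-5-hydroxy-4-methoxy-1-[(2E,6E)-3,7,11-trimethyldodeca-2,6,10-trien-1-yl]-7-oxabicyclo[4.1.0]hept-3-en-2-one
Conditions: Bu4NF, AcOH, THF, 0 °C → rt
Reagents that add atoms: none
Why: Fluoride desilylation buffered with acetic acid should free the C6 hydroxyl without base-induced damage to the epoxy ketone; the hydroxyl is cis to the epoxide, so no Payne rearrangement is possible.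

**Compound list**

1 | 2-bromoallyl alcohol (2-bromoprop-2-en-1-ol) | OCC(Br)=C | starting material
2 | (2E,6E)-farnesyl bromide | BrC/C=C(\C)CC/C=C(\C)CCC=C(C)C | starting material
3 | lithium 2-lithioprop-2-en-1-olate (dilithiated allyl alcohol) | [Li]OCC([Li])=C | intermediate
4 | lithium 2-(chlorozincio)prop-2-en-1-olate (alkenylzinc chloride) | [Li]OCC(=C)[Zn]Cl | intermediate
5 | (4E,8E)-5,9,13-trimethyl-2-methylidenetetradeca-4,8,12-trien-1-ol | OCC(=C)C/C=C(\C)CC/C=C(\C)CCC=C(C)C | intermediate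
6 | [(2S)-2-[(2E,6E)-3,7,11-trimethyldodeca-2,6,10-trien-1-yl]oxiran-2-yl]methanol | OC[C@@]1(C/C=C(\C)CC/C=C(\C)CCC=C(C)C)CO1 | intermediate
7 | (2S,4E,8E)-2-{[(4-methoxybenzyl)oxy]methyl}-5,9,13-trimethyltetradeca-4,8,12-triene-1,2-diol | OC[C@@](O)(C/C=C(\C)CC/C=C(\C)CCC=C(C)C)COCc1ccc(OC)cc1 | intermediate
8 | (2R,4E,8E)-2-{[(4-methoxybenzyl)oxy]methyl}-5,9,13-trimethyl-1,2-bis[(triethylsilyl)oxy]tetradeca-4,8,12-triene | CC[Si](CC)(CC)OC[C@@](O[Si](CC)(CC)CC)(C/C=C(\C)CC/C=C(\C)CCC=C(C)C)COCc1ccc(OC)cc1 | intermediate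
9 | (2R,4E,8E)-2-{[(4-methoxybenzyl)oxy]methyl}-5,9,13-trimethyl-2-[(triethylsilyl)oxy]tetradeca-4,8,12-trienal | O=C[C@@](O[Si](CC)(CC)CC)(C/C=C(\C)CC/C=C(\C)CCC=C(C)C)COCc1ccc(OC)cc1 | intermediate
10 | tert-butyl(diphenyl)(prop-2-yn-1-yloxy)silane | C#CCO[Si](c1ccccc1)(c1ccccc1)C(C)(C)C | starting material
11 | lithium acetylide of 10 | [Li]C#CCO[Si](c1ccccc1)(c1ccccc1)C(C)(C)C | intermediate
12 | (5R,7E,11E)-1-[(tert-butyldiphenylsilyl)oxy]-5-{[(4-methoxybenzyl)oxy]methyl}-8,12,16-trimethyl-5-[(triethylsilyl)oxy]heptadeca-7,11,15-trien-2-yn-4-ol (C4 epimers) | OC(C#CCO[Si](c1ccccc1)(c1ccccc1)C(C)(C)C)[C@@](O[Si](CC)(CC)CC)(C/C=C(\C)CC/C=C(\C)CCC=C(C)C)COCc1ccc(OC)cc1 | intermediate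
13 | (5R,7E,11E)-1-[(tert-butyldiphenylsilyl)oxy]-5-{[(4-methoxybenzyl)oxy]methyl}-8,12,16-trimethyl-5-[(triethylsilyl)oxy]heptadeca-7,11,15-trien-2-yn-4-one | O=C(C#CCO[Si](c1ccccc1)(c1ccccc1)C(C)(C)C)[C@@](O[Si](CC)(CC)CC)(C/C=C(\C)CC/C=C(\C)CCC=C(C)C)COCc1ccc(OC)cc1 | intermediate
14 | (2E,5R,7E,11E)-1-[(tert-butyldiphenylsilyl)oxy]-2-methoxy-5-{[(4-methoxybenzyl)oxy]methyl}-8,12,16-trimethyl-5-[(triethylsilyl)oxy]heptadeca-2,7,11,15-tetraen-4-one | O=C(/C=C(OC)\CO[Si](c1ccccc1)(c1ccccc1)C(C)(C)C)[C@@](O[Si](CC)(CC)CC)(C/C=C(\C)CC/C=C(\C)CCC=C(C)C)COCc1ccc(OC)cc1 | intermediate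
15 | (2E,5R,7E,11E)-1-[(tert-butyldiphenylsilyl)oxy]-5-(hydroxymethyl)-2-methoxy-8,12,16-trimethyl-5-[(triethylsilyl)oxy]heptadeca-2,7,11,15-tetraen-4-one | O=C(/C=C(OC)\CO[Si](c1ccccc1)(c1ccccc1)C(C)(C)C)[C@@](O[Si](CC)(CC)CC)(C/C=C(\C)CC/C=C(\C)CCC=C(C)C)CO | intermediate
16 | (2R,4E)-6-[(tert-butyldiphenylsilyl)oxy]-5-methoxy-3-oxo-2-[(triethylsilyl)oxy]-2-[(2E,6E)-3,7,11-trimethyldodeca-2,6,10-trien-1-yl]hex-4-enal | O=C[C@](O[Si](CC)(CC)CC)(C/C=C(\C)CC/C=C(\C)CCC=C(C)C)C(=O)/C=C(OC)\CO[Si](c1ccccc1)(c1ccccc1)C(C)(C)C | intermediate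
17 | potassium dienolate of 16 (C4 cis to C1 across C3=C2, silyloxy group outer at C6) | O=C[C@](O[Si](CC)(CC)CC)(C/C=C(\C)CC/C=C(\C)CCC=C(C)C)/C([O-])=C\C(OC)=C\O[Si](c1ccccc1)(c1ccccc1)C(C)(C)C.[K+] | intermediate
18 | (4S,5S,6R)-4-[(tert-butyldiphenylsilyl)oxy]-5-hydroxy-3-methoxy-6-[(triethylsilyl)oxy]-6-[(2E,6E)-3,7,11-trimethyldodeca-2,6,10-trien-1-yl]cyclohex-2-en-1-one | COC1=CC(=O)[C@@](O[Si](CC)(CC)CC)(C/C=C(\C)CC/C=C(\C)CCC=C(C)C)[C@@H](O)[C@@H]1O[Si](c2ccccc2)(c2ccccc2)C(C)(C)C | intermediate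
19 | (4S,5S,6R)-4-[(tert-butyldiphenylsilyl)oxy]-5,6-dihydroxy-3-methoxy-6-[(2E,6E)-3,7,11-trimethyldodeca-2,6,10-trien-1-yl]cyclohex-2-en-1-one | COC1=CC(=O)[C@@](O)(C/C=C(\C)CC/C=C(\C)CCC=C(C)C)[C@@H](O)[C@@H]1O[Si](c2ccccc2)(c2ccccc2)C(C)(C)C | intermediate
20 | (4S,5S,6R)-4-[(tert-butyldiphenylsilyl)oxy]-6-hydroxy-3-methoxy-5-[(methylsulfonyl)oxy]-6-[(2E,6E)-3,7,11-trimethyldodeca-2,6,10-trien-1-yl]cyclohex-2-en-1-one | COC1=CC(=O)[C@@](O)(C/C=C(\C)CC/C=C(\C)CCC=C(C)C)[C@@H](OS(C)(=O)=O)[C@@H]1O[Si](c2ccccc2)(c2ccccc2)C(C)(C)C | intermediate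
21 | (1R,5S,6R)-5-[(tert-butyldiphenylsilyl)oxy]-4-methoxy-1-[(2E,6E)-3,7,11-trimethyldodeca-2,6,10-trien-1-yl]-7-oxabicyclo[4.1.0]hept-3-en-2-one | COC1=CC(=O)[C@]2(C/C=C(\C)CC/C=C(\C)CCC=C(C)C)O[C@@H]2[C@@H]1O[Si](c3ccccc3)(c3ccccc3)C(C)(C)C | intermediate
22 | yanuthone X2, (1R,5S,6R)-5-hydroxy-4-methoxy-1-[(2E,6E)-3,7,11-trimethyldodeca-2,6,10-trien-1-yl]-7-oxabicyclo[4.1.0]hept-3-en-2-one | COC1=CC(=O)[C@]2(C/C=C(\C)CC/C=C(\C)CCC=C(C)C)O[C@@H]2[C@@H]1O | target

**Step count**

Total: 14 steps. Longest linear sequence: 14 steps (1 and 2 to 22); the alkyne 10 enters in step 6.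

**Steps most likely to fail**

Step 11. The dienolate may form mainly as the rotamer with the enolate oxygen, not C4, cis to C1. That rotamer cannot reach the aldehyde, and if proton return is too slow it would be consumed by intermolecular aldol addition or by amide addition to the aldehyde. The fallback sets out from 16 and comes back at 18. The dienolate would be generated with KN(SiMe3)2 at −78 °C and quenched at once with acetic acid. Kinetic α-protonation should give the deconjugated keto aldehyde (2R)-6-[(tert-butyldiphenylsilyl)oxy]-5-methoxy-3-oxo-2-[(triethylsilyl)oxy]-2-[(2E,6E)-3,7,11-trimethyldodeca-2,6,10-trien-1-yl]hex-5-enal F1, in which C3–C2 is a freely rotating single bond. Its electron-rich enol ether would then be closed onto the aldehyde with BF3·OEt2 and 2,6-di-tert-butylpyridine in CH2Cl2 at −78 °C, a Mukaiyama-type (Prins) aldol. Loss of the C2 proton from the resulting oxocarbenium ion restores the vinylogous ester 18.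

Step 1. The coupling may suffer allylic transposition (attack at the tertiary allyl terminus), E/Z scrambling through the π-allyl intermediate, or homocoupling of the allyl partner. The fallback sets out from 2 and comes back at 5. Sodium triethyl phosphonoacetate (NaH, THF) would be alkylated with 2 to give ethyl (4E,8E)-2-(diethoxyphosphoryl)-5,9,13-trimethyltetradeca-4,8,12-trienoate F2. A Horner–Wadsworth–Emmons reaction with aqueous formaldehyde and K2CO3 would give ethyl (4E,8E)-5,9,13-trimethyl-2-methylidenetetradeca-4,8,12-trienoate F3. Reduction with i-Bu2AlH in CH2Cl2 at −78 °C would give 5.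

Step 13. Sulfonylation of the tertiary hydroxyl, or a base-induced acyloin shift of the free α-hydroxy ketone, may compete with selective C5 mesylation. The fallback sets out from 18 and comes back at 20. The C5 hydroxyl would be mesylated while the C4 oxygen is still silylated (MsCl, Et3N, DMAP, CH2Cl2), giving (4S,5S,6R)-4-[(tert-butyldiphenylsilyl)oxy]-3-methoxy-5-[(methylsulfonyl)oxy]-6-[(triethylsilyl)oxy]-6-[(2E,6E)-3,7,11-trimethyldodeca-2,6,10-trien-1-yl]cyclohex-2-en-1-one F4. Buffered HF·pyridine would then remove the triethylsilyl group to give 20, which K2CO3 in methanol would close to 21.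

**Further compounds**

F1 | step 11 | (2R)-6-[(tert-butyldiphenylsilyl)oxy]-5-methoxy-3-oxo-2-[(triethylsilyl)oxy]-2-[(2E,6E)-3,7,11-trimethyldodeca-2,6,10-trien-1-yl]hex-5-enal (enol ether geometry not defined) | O=C[C@](O[Si](CC)(CC)CC)(C/C=C(\C)CC/C=C(\C)CCC=C(C)C)C(=O)CC(OC)=CO[Si](c1ccccc1)(c1ccccc1)C(C)(C)C
F2 | step 1 | ethyl (4E,8E)-2-(diethoxyphosphoryl)-5,9,13-trimethyltetradeca-4,8,12-trienoate | CCOC(=O)C(C/C=C(\C)CC/C=C(\C)CCC=C(C)C)P(=O)(OCC)OCC
F3 | step 1 | ethyl (4E,8E)-5,9,13-trimethyl-2-methylidenetetradeca-4,8,12-trienoate | CCOC(=O)C(=C)C/C=C(\C)CC/C=C(\C)CCC=C(C)C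
F4 | step 13 | (4S,5S,6R)-4-[(tert-butyldiphenylsilyl)oxy]-3-methoxy-5-[(methylsulfonyl)oxy]-6-[(triethylsilyl)oxy]-6-[(2E,6E)-3,7,11-trimethyldodeca-2,6,10-trien-1-yl]cyclohex-2-en-1-one | COC1=CC(=O)[C@@](O[Si](CC)(CC)CC)(C/C=C(\C)CC/C=C(\C)CCC=C(C)C)[C@@H](OS(C)(=O)=O)[C@@H]1O[Si](c2ccccc2)(c2ccccc2)C(C)(C)C
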